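**Retrosynthetic overview**

1. Numbering: ring A = C1 (quaternary, methyl C15), C2, C3, C4 (isopropyl carbinol), C5 (fusion CH); ring B = C5, C6 (ester), C7, C8 (spiro-epoxide, CH2 = C14), C9, C10, C1; α is the face of H5, β that of C15. The route rests on the 1,4-relation of the oxygens at C10 and C6 through the fusion bond C1–C5: ring A is a masked trans-cyclopentane-1,2-dicarbaldehyde, and C1–C5 is the bond that an oxidative coupling of two enol ethers makes.
2. Ring A (first): anodic cyclisation of the acyclic bis(methyl enol ether) 12, obtained by ring-opening ozonolysis of (S)-terpinen-4-ol with C4 already in place, gives bis-acetal 13 and sets the quaternary C1.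
3. Ring B (second): the two formyl groups are told apart by enolisability (only C6), C10 becomes a vinyl group, C6 takes C7–C9 in a chelation-controlled Mukaiyama aldol, and ring-closing metathesis closes C9=C10 as an enone.
4. End game: α-face dihydroxylation of C9=C10, methylenation of the C8 ketone, and C9-hydroxyl-directed epoxidation of C8=C14; the isovalerate is placed on C6 before ring closure.

Key step: step 6

Assumption: (S)-terpinen-4-ol is used enantiomerically pure, and the enol ethers 8, 9, 10, 12, 15 and 17 are carried as E/Z mixtures (one geometry is drawn where a geometry is written), which is without consequence because that geometry is lost on oxidation or protonation.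

**Route**

Step 1
Reactants: 1 (S)-terpinen-4-ol
Product: 2 triethylsilyl ether of 1
Conditions: Et3SiOTf, 2,6-lutidine, CH2Cl2, 0 °C to rt
Reagents that add atoms: triethylsilyl trifluoromethanesulfonate, CC[Si](CC)(CC)OS(=O)(=O)C(F)(F)F
Why: Silylation of the hindered tertiary alcohol with a silyl triflate and 2,6-lutidine (silyl ether formation) should go cleanly, and masking C4–OH keeps it from closing onto the C1 carbonyl that ozonolysis creates; C4 is not touched.

Step 2
Reactants: 2 triethylsilyl ether of 1; 3 methanol
Product: 7 hydroxy acetal CH3-CH(OH)-CH2CH2-C4(OSiEt3)(iPr)-CH2-CH(OMe)2 (C1 carbinol as epimer mixture), via methoxy hydroperoxide aldehyde 4 (not isolated), via methoxy hydroperoxide acetal 5 (not isolated), via keto acetal 6 (not isolated)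
Conditions: O3, CH2Cl2/MeOH 5:1, −78 °C; TsOH·H2O (cat.), rt; NaHCO3; NaBH4, 0 °C
Reagents that add atoms: ozone, [O-][O+]=O; methanol (3), CO
Why: Ozonolysis of the trisubstituted ring alkene in methanol (Criegee mechanism) should place the carbonyl oxide on the more substituted C1, where methanol traps it as the methoxy hydroperoxide, and leave C6 as an aldehyde that TsOH/MeOH acetalises, after which NaBH4 reduces the peroxide and the released methyl ketone, so the two ends of the opened ring come out differentiated.

Step 3
Reactants: 7 hydroxy acetal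
Product: 9 hydroxy enol ether CH3-CH(OH)-CH2CH2-C4(OSiEt3)(iPr)-CH=CH-OMe, via trimethylsilyl ether 8 (not isolated)
Conditions: Me3SiOTf (2.5 equiv), iPr2NEt (3 equiv), CH2Cl2, −20 °C to rt; then K2CO3, MeOH, 0 °C
Reagents that add atoms: none
Why: Silyl triflate/amine elimination of methanol from a dimethyl acetal (ionisation to the oxocarbenium ion, loss of a C5 proton) should give the C5=C6 methyl enol ether, and it is run before the C10=C1 enol ether exists, with the C1 oxygen held as a transient silyl ether, so that no π-nucleophile can add to the oxocarbenium ion (Prins-type closure); K2CO3/MeOH then frees the secondary alcohol without touching the tertiary silyl ether.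

Step 4
Reactants: 9 hydroxy enol ether
Product: 10 keto enol ether CH3-CO-CH2CH2-C4(OSiEt3)(iPr)-CH=CH-OMe
Conditions: SO3·pyridine, DMSO, iPr2NEt, CH2Cl2, 0 °C
Reagents that add atoms: none
Why: Parikh–Doering oxidation is non-acidic and should convert the secondary alcohol into the methyl ketone without harming the enol ether or the tertiary allylic silyl ether.

Step 5
Reactants: 10 keto enol ether; 11 (methoxymethyl)triphenylphosphonium chloride
Product: 12 bis(methyl enol ether) 1,7-dimethoxy-2-methyl-5-isopropyl-5-(triethylsilyloxy)hepta-1,6-diene (MeO-C10H=C1(CH3)-C2H2-C3H2-C4(OSiEt3)(iPr)-C5H=C6H-OMe)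
Conditions: KOtBu, THF, 0 °C to rt
Reagents that add atoms: (methoxymethyl)triphenylphosphonium chloride (11), COC[P+](c1ccccc1)(c1ccccc1)c1ccccc1.[Cl-]
Why: Wittig methoxymethylenation of an unhindered methyl ketone should give the trisubstituted enol ether as an E/Z mixture, both isomers of which converge in step 6.

Step 6
Reactants: 12 bis(methyl enol ether); 3 methanol
Product: 13 ring A bis(dimethyl acetal): cyclopentane with C1 (β-CH3, α-CH(OMe)2), C4 (β-OSiEt3, α-iPr) and C5 (β-CH(OMe)2, α-H)
Conditions: reticulated vitreous carbon anode, Pt cathode, undivided cell, constant current 8 mA (2.2 F/mol), 0.1 M LiClO4, MeOH/THF 1:4, 2,6-lutidine, rt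
Reagents that add atoms: methanol (3), CO
Why: Intramolecular anodic olefin coupling of a bis enol ether: the more electron-rich trisubstituted enol ether C10=C1 gives up an electron at the anode, which makes C1 electrophilic (polarity reversal), C5 of the second enol ether adds to it, the resulting C10 radical is oxidised again, and methanol caps both oxocarbenium ions as dimethyl acetals. Ring A closes in a 5-exo-trig mode with respect to both double bonds (C10 and C6 stay outside the ring), and the closest known reaction type is the anodic cyclisation of bis enol ethers to cyclopentane 1,4-bis-acetals, including closures onto a methyl-bearing carbon that create a quaternary centre. At C5 the new bond should form anti to the isopropyl group, the larger of the two C4 substituents, so that the C6 arm lies cis to the silyloxy group (β). At C1 the two methoxy-bearing termini should stay anti about the forming bond, keeping the developing oxocarbenium charge at C6 away from the radical-cation terminus C10, which puts C10 α and C15 β. The step needs C–C bond formation to outrun methanol capture of the radical cation and needs C1 to be set relative to C4; the five-membered closure in a buffered medium with no other nucleophile serves the first, the isopropyl/silyloxy pair on C4 the second, and C5 is set again under thermodynamic control in step 10.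

Step 7
Reactants: 13 ring A bis(dimethyl acetal)
Product: 14 ring A dialdehyde (C1: β-CH3, α-CHO; C4: β-OSiEt3, α-iPr; C5: β-CHO)
Conditions: CF3CO2H/H2O/CHCl3 1:1:8, 0 °C
Reagents that add atoms: water, O
Why: Acid-catalysed acetal hydrolysis should free both formyl groups, which cannot close to a cyclic bis-hemiacetal because they are trans on ring A, while the hindered tertiary silyl ether should survive brief cold aqueous acid.

Step 8
Reactants: 14 ring A dialdehyde
Product: 15 C6 triethylsilyl enol ether of 14 (C5=C6H-OSiEt3, C10 aldehyde free)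
Conditions: Et3SiOTf (1.3 equiv), Et3N, CH2Cl2, −78 to 0 °C
Reagents that add atoms: triethylsilyl trifluoromethanesulfonate, CC[Si](CC)(CC)OS(=O)(=O)C(F)(F)F
Why: Soft enolisation with a silyl triflate and Et3N (silyl enol ether formation) can only take place at C6, because the C10 aldehyde sits on quaternary C1 and has no α-hydrogen, which differentiates the two formyl groups; C5 becomes sp2 and is set again in step 10.

Step 9
Reactants: 15 C6 silyl enol ether aldehyde; 16 methyltriphenylphosphonium bromide
Product: 17 C1-vinyl compound (C10H=CH2 on C1, C5=C6H-OSiEt3, C4-OSiEt3)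
Conditions: KN(SiMe3)2, THF, 0 °C to rt
Reagents that add atoms: methyltriphenylphosphonium bromide (16), C[P+](c1ccccc1)(c1ccccc1)c1ccccc1.[Br-]
Why: Wittig methylenation of the remaining non-enolisable neopentyl aldehyde should give the C1 vinyl group, the silyl enol ether and the silyl ether being inert to the ylide.

Step 10
Reactants: 17 C1-vinyl silyl enol ether
Product: 18 hydroxy aldehyde (C1: β-CH3, α-vinyl; C4: β-OH, α-iPr; C5: β-CHO, α-H)
Conditions: Bu4NF/AcOH 1:1, THF, 0 °C to rt
Reagents that add atoms: none
Why: Fluoride cleaves the enol silane and the tertiary silyl ether (desilylation), and under the buffered conditions C5 should settle under thermodynamic control through enol–aldehyde equilibration with the formyl group β, trans to the isopropyl and vinyl groups and hydrogen-bonded to the cis C4 hydroxyl.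

Step 11
Reactants: 18 hydroxy aldehyde; 19 2-(trimethylsilyloxy)buta-1,3-diene
Product: 20 aldol, the vinyl ketone C6H(OH)-C7H2-C8(=O)-C9H=CH2 on C5 (C6 oxygen as in the target, 6α after ring closure)
Conditions: Me2AlCl (2.2 equiv), CH2Cl2, −78 °C; then 19 (2 equiv), −78 °C
Reagents that add atoms: 2-(trimethylsilyloxy)buta-1,3-diene (19), C=CC(=C)O[Si](C)(C)C
Why: Chelation-controlled Mukaiyama aldol addition: Me2AlCl turns C4–OH into an aluminium alkoxide that binds the C6 carbonyl oxygen in a six-membered chelate lying under ring A, and the dienol silane should attack C6 through its terminal CH2 from the exposed face, away from ring A and C15, which gives the 6α-oxygen (1,3-anti to O4).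

Step 12
Reactants: 20 aldol; 21 3-methylbutanoyl chloride (isovaleryl chloride)
Product: 22 C6 isovalerate of 20
Conditions: pyridine, DMAP (cat.), CH2Cl2, 0 °C
Reagents that add atoms: 3-methylbutanoyl chloride (21), CC(C)CC(Cl)=O
Why: Acylation of the secondary alcohol with the acid chloride under DMAP catalysis should spare the hindered tertiary C4–OH and, by capping O6 at once, prevents conjugate addition of that hydroxyl to the vinyl ketone.

Step 13
Reactants: 22 C6 isovalerate
Product: 23 trans-fused bicyclic enone (C8 ketone, C9=C10, 6α-isovalerate, 4β-OH)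
Conditions: second-generation Hoveyda–Grubbs catalyst RuCl2(H2IMes)(=CH-C6H4-2-OiPr) (10 mol %), toluene (2 mM), 80 °C
Reagents that add atoms: none
Why: Ring-closing metathesis between the vinyl ketone and the C1 vinyl group should close ring B as the trans-fused cycloheptenone with a necessarily cis C9=C10 bond, high dilution favouring the seven-membered closure over dimerisation.

Step 14
Reactants: 23 bicyclic enone
Product: 24 9α,10α-dihydroxy C8 ketone
Conditions: OsO4 (5 mol %), N-methylmorpholine N-oxide, citric acid, tBuOH/H2O 1:1, rt
Reagents that add atoms: osmium tetroxide (oxygen carrier), O=[Os](=O)(=O)=O; N-methylmorpholine N-oxide, C[N+]1([O-])CCOCC1; water, O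
Why: Osmium-catalysed syn-dihydroxylation (Upjohn conditions, citric acid for the electron-poor alkene) should occur on the α face of C9=C10, anti to the axial C15 methyl on the neighbouring fusion carbon C1, setting 9α-OH and 10α-OH together.

Step 15
Reactants: 24 dihydroxy ketone
Product: 25 9α,10α-acetonide of 24
Conditions: Me2C(OMe)2, pyridinium p-toluenesulfonate (cat.), CH2Cl2, rt
Reagents that add atoms: 2,2-dimethoxypropane, COC(C)(C)OC
Why: Acetonide formation on the cis-diol keeps the α-ketol from chelating or rearranging under the Lewis-acidic methylenation that follows; no stereocentre is affected.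

Step 16
Reactants: 25 acetonide ketone; 26 dibromomethane
Product: 27 C8=C14 methylene acetonide
Conditions: Zn, TiCl4, THF/CH2Cl2, 0 °C to rt
Reagents that add atoms: dibromomethane (26), BrCBr
Why: Takai–Lombardo methylenation is non-basic, so the C8 ketone should become the C8=C14 methylene group without β-elimination of the C6 ester or epimerisation at C9.

Step 17
Reactants: 27 methylene acetonide
Product: 28 4β,9α,10α-triol with C8=C14 and 6α-isovalerate
Conditions: AcOH/H2O 4:1, 40 °C
Reagents that add atoms: none
Why: Mild aqueous acid hydrolyses the acetonide (acetal hydrolysis), freeing the allylic 9α-OH that directs the last step, and should leave the ester and the tertiary alcohol untouched.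

Step 18
Reactants: 28 triol alkene
Product: 29 target CNP0307265.1
Conditions: VO(acac)2 (cat.), tBuOOH, CH2Cl2, 0 °C to rt
Reagents that add atoms: tert-butyl hydroperoxide, CC(C)(C)OO
Why: Vanadium-catalysed hydroxyl-directed epoxidation: the vanadate ester of the allylic 9α-OH, supported by the homoallylic 10α-OH, should deliver oxygen to the same α face of C8=C14, giving the spiro-epoxide with O α and C14 β.

**Compound list**

1 | (S)-terpinen-4-ol | CC1=CC[C@](O)(C(C)C)CC1 | starting material
2 | triethylsilyl ether of 1 | CC1=CC[C@](O[Si](CC)(CC)CC)(C(C)C)CC1 | intermediate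
3 | methanol | CO | starting material
4 | methoxy hydroperoxide aldehyde (C1 bears OMe and OOH, C6 aldehyde) | CC(OC)(OO)CC[C@@](O[Si](CC)(CC)CC)(C(C)C)CC=O | intermediate (not isolated)
5 | methoxy hydroperoxide dimethyl acetal | CC(OC)(OO)CC[C@@](O[Si](CC)(CC)CC)(C(C)C)CC(OC)OC | intermediate (not isolated)
6 | keto acetal, 7,7-dimethoxy-5-isopropyl-5-(triethylsilyloxy)heptan-2-one | CC(=O)CC[C@@](O[Si](CC)(CC)CC)(C(C)C)CC(OC)OC | intermediate (not isolated)
7 | hydroxy acetal, 7,7-dimethoxy-5-isopropyl-5-(triethylsilyloxy)heptan-2-ol (C2 epimers) | CC(O)CC[C@@](O[Si](CC)(CC)CC)(C(C)C)CC(OC)OC | intermediate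
8 | trimethylsilyl ether of 9 | CC(O[Si](C)(C)C)CC[C@@](O[Si](CC)(CC)CC)(C(C)C)/C=C/OC | intermediate (not isolated)
9 | hydroxy enol ether, 7-methoxy-5-isopropyl-5-(triethylsilyloxy)hept-6-en-2-ol | CC(O)CC[C@@](O[Si](CC)(CC)CC)(C(C)C)/C=C/OC | intermediate
10 | keto enol ether, 7-methoxy-5-isopropyl-5-(triethylsilyloxy)hept-6-en-2-one | CC(=O)CC[C@@](O[Si](CC)(CC)CC)(C(C)C)/C=C/OC | intermediate
11 | (methoxymethyl)triphenylphosphonium chloride | COC[P+](c1ccccc1)(c1ccccc1)c1ccccc1.[Cl-] | starting material
12 | bis(methyl enol ether), 1,7-dimethoxy-2-methyl-5-isopropyl-5-(triethylsilyloxy)hepta-1,6-diene | CO/C=C(\C)CC[C@@](O[Si](CC)(CC)CC)(C(C)C)/C=C/OC | intermediate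
13 | ring A trans bis(dimethyl acetal) | COC(OC)[C@@]1(C)CC[C@@](O[Si](CC)(CC)CC)(C(C)C)[C@@H]1C(OC)OC | intermediate
14 | ring A trans dialdehyde | O=C[C@@]1(C)CC[C@@](O[Si](CC)(CC)CC)(C(C)C)[C@@H]1C=O | intermediate
15 | C6 triethylsilyl enol ether, C10 aldehyde | O=C[C@@]1(C)CC[C@@](O[Si](CC)(CC)CC)(C(C)C)C1=CO[Si](CC)(CC)CC | intermediate
16 | methyltriphenylphosphonium bromide | C[P+](c1ccccc1)(c1ccccc1)c1ccccc1.[Br-] | starting material
17 | C1-vinyl C6 silyl enol ether | C=C[C@@]1(C)CC[C@@](O[Si](CC)(CC)CC)(C(C)C)C1=CO[Si](CC)(CC)CC | intermediate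
18 | hydroxy aldehyde (1β-methyl-1α-vinyl, 4β-hydroxy-4α-isopropyl, 5β-formyl cyclopentane) | C=C[C@@]1(C)CC[C@@](O)(C(C)C)[C@@H]1C=O | intermediate
19 | 2-(trimethylsilyloxy)buta-1,3-diene | C=CC(=C)O[Si](C)(C)C | starting material
20 | aldol, β-hydroxy vinyl ketone at C6–C9 | C=CC(=O)C[C@H](O)[C@H]1[C@](O)(C(C)C)CC[C@]1(C)C=C | intermediate
21 | 3-methylbutanoyl chloride | CC(C)CC(Cl)=O | starting material
22 | C6 isovalerate of 20 | C=CC(=O)C[C@H](OC(=O)CC(C)C)[C@H]1[C@](O)(C(C)C)CC[C@]1(C)C=C | intermediate
23 | trans-fused enone (C8=O, C9=C10) | CC(C)CC(=O)O[C@H]1CC(=O)C=C[C@@]2(C)CC[C@@](O)(C(C)C)[C@H]12 | intermediate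
24 | 9α,10α-dihydroxy C8 ketone | CC(C)CC(=O)O[C@H]1CC(=O)[C@@H](O)[C@@H](O)[C@@]2(C)CC[C@@](O)(C(C)C)[C@H]12 | intermediate
25 | 9α,10α-acetonide C8 ketone | CC(C)CC(=O)O[C@H]1CC(=O)[C@H]3OC(C)(C)O[C@H]3[C@@]2(C)CC[C@@](O)(C(C)C)[C@H]12 | intermediate
26 | dibromomethane | BrCBr | starting material
27 | 9α,10α-acetonide with C8=C14 | CC(C)CC(=O)O[C@H]1CC(=C)[C@H]3OC(C)(C)O[C@H]3[C@@]2(C)CC[C@@](O)(C(C)C)[C@H]12 | intermediate
28 | 4β,9α,10α-triol with C8=C14, 6α-isovalerate | CC(C)CC(=O)O[C@H]1CC(=C)[C@@H](O)[C@@H](O)[C@@]2(C)CC[C@@](O)(C(C)C)[C@H]12 | intermediate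
29 | CNP0307265.1 | CC(C)CC(=O)O[C@H]1C[C@]2(CO2)[C@@H](O)[C@@H](O)[C@@]2(C)CC[C@@](O)(C(C)C)[C@H]12 | target

**Step count and risks**

Total step count: 18. Longest linear sequence: 18 steps (1 to 29).

Steps most likely to fail:

Step 6 (anodic coupling). Methanol may capture the radical cation before the congested C1–C5 bond forms, the two faces of C1 may be poorly discriminated, and the allylic silyloxy group may be lost oxidatively. The fallback closes the same bond by palladium-catalysed allylic alkylation of an enamine; it sets out from keto acetal 6, which is isolated when step 2 is worked up with Me2S in place of NaBH4, and comes back at 18. Ketone 6 is olefinated with triethyl phosphonoacetate and NaH (Horner–Wadsworth–Emmons) to the (E)-unsaturated ester F1, which iBu2AlH reduces to the allylic alcohol F2. Methyl chloroformate and pyridine give the allylic methyl carbonate F3, and mild aqueous acid (pyridinium p-toluenesulfonate, acetone/water) unmasks C6 to give the carbonate aldehyde F4. With Pd(PPh3)4 and pyrrolidine, C5 of the enamine should attack the methyl-bearing terminus C1 of the π-allyl complex (Tsuji–Trost, 5-exo), giving the silyl-protected vinyl aldehyde F5 with quaternary C1. Buffered Bu4NF then removes the silyl ether to reach 18.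

Step 11 (Mukaiyama aldol). The dienol silane may be protodesilylated at the hydroxyl-bearing Lewis-acid chelate before it adds, the new C6 hydroxyl may add in conjugate fashion to the vinyl ketone, and the facial bias falls if the chelate does not hold. The fallback builds the vinyl ketone in two steps through an amide enolate; it sets out from 18 and comes back at 20. The lithium enolate of N-methoxy-N-methylacetamide (LiN(iPr)2, THF, −78 °C, in excess so that O4 is a lithium alkoxide that chelates the aldehyde) gives the β-hydroxy Weinreb amide F6. Vinylmagnesium bromide in excess, followed by a cold acidic quench (Weinreb ketone synthesis), then gives 20.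

Step 13 (ring-closing metathesis). Initiation at the neopentyl vinyl group may be slow, the enone oxygen may tie up the ruthenium carbene, and intermolecular metathesis may take over. The fallback closes C9=C10 by an intramolecular Horner–Wadsworth–Emmons reaction; it sets out from 18 and comes back at 23. The dianion of dimethyl (2-oxopropyl)phosphonate (NaH, then nBuLi) adds through its terminal carbon to the C6 aldehyde of 18 to give the hydroxy ketophosphonate F7, which isovaleryl chloride and pyridine convert into the ester F8. Ozonolysis of the C1 vinyl group (O3, then PPh3) returns the C10 aldehyde in the ketophosphonate aldehyde F9, and LiCl with iPr2NEt in MeCN at high dilution (Masamune–Roush conditions) closes the ring to 23.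

**Further compounds**

F1 | step 6 | ethyl (E)-enoate from 6 (CO2Et on C10) | CCOC(=O)/C=C(\C)CC[C@@](O[Si](CC)(CC)CC)(C(C)C)CC(OC)OC
F2 | step 6 | (E)-allylic alcohol | OC/C=C(\C)CC[C@@](O[Si](CC)(CC)CC)(C(C)C)CC(OC)OC
F3 | step 6 | allylic methyl carbonate | COC(=O)OC/C=C(\C)CC[C@@](O[Si](CC)(CC)CC)(C(C)C)CC(OC)OC
F4 | step 6 | carbonate aldehyde (C6 aldehyde free) | COC(=O)OC/C=C(\C)CC[C@@](O[Si](CC)(CC)CC)(C(C)C)CC=O
F5 | step 6 | silyl-protected vinyl aldehyde (triethylsilyl ether of 18) | C=C[C@@]1(C)CC[C@@](O[Si](CC)(CC)CC)(C(C)C)[C@@H]1C=O
F6 | step 11 | β-hydroxy Weinreb amide | CON(C)C(=O)C[C@H](O)[C@H]1[C@](O)(C(C)C)CC[C@]1(C)C=C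
F7 | step 13 | hydroxy ketophosphonate | COP(=O)(OC)CC(=O)C[C@H](O)[C@H]1[C@](O)(C(C)C)CC[C@]1(C)C=C
F8 | step 13 | ketophosphonate C6 isovalerate | COP(=O)(OC)CC(=O)C[C@H](OC(=O)CC(C)C)[C@H]1[C@](O)(C(C)C)CC[C@]1(C)C=C
F9 | step 13 | ketophosphonate aldehyde (C10 aldehyde) | COP(=O)(OC)CC(=O)C[C@H](OC(=O)CC(C)C)[C@H]1[C@](O)(C(C)C)CC[C@]1(C)C=O
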